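Remark on numbering and one assumption: ring A is C1 (ester carbinol)–C2 (free carbinol)–C3 (CH2)–C4–C9–C10 and ring B is C4=C5–C6(=O)–C7(OH)=C8–C9. C9 carries the angular methyl, C10 the secondary methyl, and O1, O2, O6, O7 are the oxygens on those carbons. Compound 15 is assumed to be carried on as a mixture of epimers at C7, because that centre becomes sp2 in step 11.

## The problem

Septeremophilane G (28) joins a flat, cross-conjugated diosphenol ring B (C4=C5–C6(=O)–C7(OH)=C8) through C4 and the quaternary C9 to a saturated ring A (C1–C2–C3–C4–C9–C10), and O1 carries a (2E,4E,6S)-6-methylocta-2,4-dienoate. Ring A holds four contiguous stereocentres: the C9 and C10 methyls are cis, the C1 ester is cis to the C10 methyl and the C2 hydroxyl is trans to the ester, which in the chair means an axial C9 methyl, an equatorial C10 methyl and two axial oxygens. C9 has to be set absolutely; C10 can then be set relative to C9, C1 relative to C10 by 1,2-induction and C2 relative to C1 in a ring closure, whereas the remote side-chain centre cannot be induced and must be bought. The functional groups are fragile: the dienone rearranges to a phenol in strong acid, the diosphenol is easily oxidised, the dienoate has an epimerisable allylic centre and accepts nucleophiles, and a free hydroxyl next to the ester invites acyl migration. Oxidations and strong bases should therefore be finished before the bicycle and the ester coexist. What makes the plan possible is the position of C3: it is γ to the C6 carbonyl through the C4=C5 bond and its neighbour C2 is a carbinol, so the C2–C3 bond can be made by a vinylogous aldol addition of the C4 methyl group of a ring B dienone to an aldehyde at C2. That methyl group is the only enolisable position of the dienone, and the quaternary C9 keeps the derived trienol ether from becoming an arene. If O7 were also a silyl enol ether, C8 would be a second nucleophilic carbon that could close a five-membered ring onto the aldehyde, so O7 is carried as an enol ester.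

## Retrosynthesis

**28 from 27 (O7–acyl bond).** The last cut removes an acyl group from O7. The enol ester 27 is an activated ester and should be cleaved by mild methanolysis without touching the hindered C1 ester. Choosing the same dienoyl group for O7 and O1 means one esterification installs both and any acyl transfer between them is degenerate. The price is one equivalent of acid 21, returned as its methyl ester.

**27 from 26 (C2–C3, key step).** Cutting C2–C3 opens ring A to the monocyclic silyl trienol ether aldehyde 26. Against cuts inside ring B or at C9–C10, this leaves no oxidation to be done on the ester-bearing bicycle, and three of the four ring stereocentres are already in place. The forward reaction must be γ-selective (C3, not C5) and must place the new C2–O bond trans to the C1 ester.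

**26 from 25, 24 and 23 (O6–Si bond, C2 oxidation level, O2 protecting group).** The trienol ether 26 comes from dienone aldehyde 25 by soft enolisation. The aldehyde comes from primary alcohol 24, and 24 from methoxymethyl ether 23. The acetal is chosen because it survives organolithium, hydride, radical oxidation and strong base, and contains no benzylic C–H.

**23 from 16 and 21 (two ester C–O bonds).** A double esterification joins diosphenol diol 16 to acid 21. The acid comes from ester 20, made from (S)-2-methylbutanal 18 and phosphonate 19 by a vinylogous Horner–Wadsworth–Emmons reaction. Aldehyde 18 comes from the commercial alcohol 17.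

**16 from 15, 14 and 13 (ring B oxygens).** The diosphenol is the enol of a 1,2-dione, reached from α′-hydroxy enone 15. That comes from enone 14 by kinetic enolate hydroxylation, and 14 from cyclohexene 13 by allylic oxidation. Doing this on the monocycle, before the dienoate is present, avoids exposing the side-chain ester to base or radicals.

**13 from 12 and 11 (C1–H bond, C1–C2 bond).** The C1 carbinol is made by Felkin–Anh reduction of ketone 12, which gives the required C1/C10 relationship. Addition of a C2 nucleophile to a C1 aldehyde would give the opposite one. Ketone 12 comes from Weinreb amide 11 and a hydroxymethyl anion equivalent.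

**11 from 9 and 6 (C9–C10 bond).** Amide 11 is made from acid 9. Cutting C9–C10 as an Ireland–Claisen bond leads to propanoate 6. The rearrangement transfers the carbinol configuration to the quaternary C9 and sets C10 through the enolate geometry. A conjugate addition of a ring enolate to a crotonate would form the same bond with much weaker control of both centres.

**6 from 5, 4, 2 and 1.** Ester 6 comes from allylic alcohol 5, made by catalytic enantioselective reduction of enone 4. Enone 4 comes from vinylogous ester 2 and MeLi, and 2 from 2-methylcyclohexane-1,3-dione 1.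

## Roads not taken

**Alternative 1:** The two methyl groups (C11 on C9, C12 on C10) are cut off together. In the forward sense a thiocarbonyl ylide, released from sulfide A2 with CsF, adds across the C9=C10 bond of bicyclic enone A1 to give the cis-fused thiolane A3; later desulfurisation reveals both methyls.

- Merits: the cis relationship of the methyls is guaranteed by a concerted suprafacial addition, and the quaternary centre is made without enolate alkylation.
- Weak points: the β,β-disubstituted enone is a reluctant dipolarophile, and the face is chosen by a C4–H centre that the target later destroys. A3 also has the wrong oxidation pattern everywhere. The C1 ketone must become the ester carbinol, C2 must be hydroxylated trans to it, and ring B must be taken from a C6 ketal to the C4=C5/C7-hydroxy dienone, all on the bicycle.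
- Comparison: this road is more certain than the chosen one for the C9/C10 relationship, which here rests on a chair preference in the Claisen step. The chosen plan sets against it that C1 is fixed by an acyclic Felkin–Anh reduction, C2 in the ring closure, and that no redox step follows on the bicycle.

**Alternative 2:** C1=C2 and C4=C5 are cut. The acyclic tetraene A4 would be closed twice by the second-generation Grubbs catalyst to the bicyclic diene ketone A5.

- Merits: both rings form in one operation from an acyclic precursor whose C9/C10 centres could be made by the same Claisen chemistry. The step count to a bicycle is lower than in the chosen plan.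
- Weak points: ring B must close through a 1,1-disubstituted alkene next to the quaternary C9, which is slow, and seven- and eight-membered pairings compete. A5 carries no oxygen at C1, C2 or C6 and has an unconjugated C7 ketone. The C1=C2 alkene would need a trans-dioxygenation that also decides which oxygen is acylated, and ring B would need two further oxidations.
- Comparison: this road wins on skeleton-building economy. The chosen plan is longer before ring closure but finishes one deprotection after it.

**Alternative 3:** C4–C9 and C5–C6 are cut. Ni(cod)2 with a triaryl phosphite (zerovalent nickel) would join the alkyne and the diene of dienynone A6 in an intramolecular [4+2] cycloaddition to give A7.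

- Merits: both rings and the quaternary centre form in one mild, atom-economical step, and the C1 ketone is well placed for later work at C1 and C2.
- Weak points: C9 must be induced by C10, which is α to the ketone and can epimerise. The diene terminus that becomes C9 is fully substituted, which slows the cycloaddition. A7 is a skipped diene with no ring B oxygen, so C6 oxidation, C7 hydroxylation, C2 hydroxylation and C1 reduction all remain for the bicycle.
- Comparison: this is the shortest way to the bicyclic skeleton. The chosen plan answers with independent, well-understood control of each stereocentre and with the oxidation pattern of ring B complete before the ester is attached.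

Key step: step 19

## Route

**Step 1**
Reactants: 1 2-methylcyclohexane-1,3-dione
Product: 2 3-(2-methylpropoxy)-2-methylcyclohex-2-en-1-one
Conditions: i-BuOH, TsOH·H2O (cat.), toluene, reflux, Dean–Stark
Reagents that add atoms: 2-methylpropan-1-ol, CC(C)CO
Why: Acid-catalysed enol etherification of a symmetric 1,3-dione with azeotropic removal of water; only one vinylogous ester can form.

**Step 2**
Reactants: 2 3-(2-methylpropoxy)-2-methylcyclohex-2-en-1-one
Product: 4 2,3-dimethylcyclohex-2-en-1-one, via tertiary allylic alcohol 3 (not isolated)
Conditions: MeLi, Et2O, −78 to 0 °C; then 1 M HCl, 0 °C to rt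
Reagents that add atoms: methyllithium, [Li]C; water, O
Why: Stork–Danheiser transposition: 1,2-addition to the vinylogous ester carbonyl, then acid-mediated ionisation of the tertiary alcohol and hydrolysis of the resulting oxocarbenium ion give the transposed enone.

**Step 3**
Reactants: 4 2,3-dimethylcyclohex-2-en-1-one
Product: 5 (1R)-2,3-dimethylcyclohex-2-en-1-ol
Conditions: (S)-2-methyl-CBS-oxazaborolidine (10 mol %), BH3·SMe2, THF, −20 °C; MeOH, then aqueous work-up
Reagents that add atoms: none
Why: Corey–Bakshi–Shibata reduction; the α-methylated alkenyl branch plays the large substituent, so the (S)-catalyst should give the (R)-alcohol, which fixes the absolute configuration of the route.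

**Step 4**
Reactants: 5 (1R)-2,3-dimethylcyclohex-2-en-1-ol
Product: 6 (1R)-2,3-dimethylcyclohex-2-en-1-yl propanoate
Conditions: EtCOCl, Et3N, DMAP (cat.), CH2Cl2, 0 °C
Reagents that add atoms: propanoyl chloride, CCC(=O)Cl
Why: DMAP-catalysed O-acylation under basic, non-ionising conditions, so the allylic carbinol centre is retained.

**Step 5**
Reactants: 6 (1R)-2,3-dimethylcyclohex-2-en-1-yl propanoate
Product: 9 (2R)-2-[(1R)-1,2-dimethylcyclohex-2-en-1-yl]propanoic acid, via (E)-silyl ketene acetal 7 (not isolated), via trimethylsilyl ester 8 (not isolated)
Conditions: LiN(i-Pr)2, THF, −78 °C; Me3SiCl, −78 to 60 °C; then 1 M HCl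
Reagents that add atoms: none
Why: Ireland–Claisen rearrangement: enolisation in THF without polar cosolvent gives the (E)-silyl ketene acetal, the suprafacial [3,3] shift transfers the carbinol configuration to the quaternary C9, and the chair-like transition state places the C10 methyl cis to the C9 methyl with respect to the future ring A (the boat would put the ketene acetal methyl over the ring and the silyloxy group over the ring methyl).

**Step 6**
Reactants: 9 (2R)-2-[(1R)-1,2-dimethylcyclohex-2-en-1-yl]propanoic acid
Product: 11 (2R)-N-methoxy-N-methyl-2-[(1R)-1,2-dimethylcyclohex-2-en-1-yl]propanamide, via acid chloride 10 (not isolated)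
Conditions: (COCl)2, DMF (cat.), CH2Cl2, 0 °C to rt; then MeNH(OMe)·HCl, pyridine, 0 °C to rt
Reagents that add atoms: N,O-dimethylhydroxylamine hydrochloride, CNOC.Cl
Why: Weinreb amide formation through the acid chloride, chosen because the acid is neopentyl-like; pyridine is used in place of a trialkylamine so that no ketene forms and C10 is not epimerised.

**Step 7**
Reactants: 11 (2R)-N-methoxy-N-methyl-2-[(1R)-1,2-dimethylcyclohex-2-en-1-yl]propanamide
Product: 12 (3R)-3-[(1R)-1,2-dimethylcyclohex-2-en-1-yl]-1-(methoxymethoxy)butan-2-one
Conditions: Bu3SnCH2OCH2OMe, n-BuLi, THF, −78 °C; then 11, −78 to −40 °C; aq NH4Cl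
Reagents that add atoms: tributyl[(methoxymethoxy)methyl]stannane, CCCC[Sn](CCCC)(CCCC)COCOC
Why: Tin–lithium exchange gives an α-alkoxymethyllithium (a hydroxymethyl anion equivalent) that adds once to the Weinreb amide, whose chelated tetrahedral intermediate releases the ketone only on quench; the low temperature keeps the α-centre C10 intact.

**Step 8**
Reactants: 12 (3R)-3-[(1R)-1,2-dimethylcyclohex-2-en-1-yl]-1-(methoxymethoxy)butan-2-one
Product: 13 (2R,3R)-3-[(1R)-1,2-dimethylcyclohex-2-en-1-yl]-1-(methoxymethoxy)butan-2-ol
Conditions: LiBH(s-Bu)3, THF, −78 °C; aq NH4Cl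
Reagents that add atoms: none
Why: Felkin–Anh reduction: the bulky hydride attacks the ketone anti to the quaternary C9 group on C10 and past the C10 hydrogen, which should give the (2R,3R) alcohol, the C1 configuration of the target.

**Step 9**
Reactants: 13 (2R,3R)-3-[(1R)-1,2-dimethylcyclohex-2-en-1-yl]-1-(methoxymethoxy)butan-2-ol
Product: 14 (4R)-4-[(2R,3R)-3-hydroxy-4-(methoxymethoxy)butan-2-yl]-3,4-dimethylcyclohex-2-en-1-one
Conditions: Rh2(cap)4 (cap = caprolactamate, 1 mol %), t-BuOOH (70% aq), K2CO3, CH2Cl2, rt
Reagents that add atoms: tert-butyl hydroperoxide, CC(C)(C)OO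
Why: Radical allylic oxidation by t-BuOO•: hydrogen abstraction at the ring CH2 next to the alkene CH (C6) gives the conjugated enone, as in the C7 oxidation of 3-hydroxy-Δ5-steroids, where a free secondary alcohol and a quaternary carbon next to the alkene are also present; the acetal and the carbinol C–H bonds are stronger than the allylic one.

**Step 10**
Reactants: 14 (4R)-4-[(2R,3R)-3-hydroxy-4-(methoxymethoxy)butan-2-yl]-3,4-dimethylcyclohex-2-en-1-one
Product: 15 (4R)-6-hydroxy-4-[(2R,3R)-3-hydroxy-4-(methoxymethoxy)butan-2-yl]-3,4-dimethylcyclohex-2-en-1-one (both epimers at the ring carbinol carbon)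
Conditions: KN(SiMe3)2 (2.3 equiv), THF, −78 °C; 2-(phenylsulfonyl)-3-phenyloxaziridine, −78 °C; aq NH4Cl
Reagents that add atoms: 2-(phenylsulfonyl)-3-phenyloxaziridine, O=S(=O)(N1OC1c1ccccc1)c1ccccc1
Why: Kinetic deprotonation of a cyclohexenone takes the α′ proton (C7), not the γ-methyl, and the cross-conjugated enolate is hydroxylated by the N-sulfonyloxaziridine (enolate oxidation); the new centre is uncontrolled and is removed in step 11.

**Step 11**
Reactants: 15 (4R)-6-hydroxy-4-[(2R,3R)-3-hydroxy-4-(methoxymethoxy)butan-2-yl]-3,4-dimethylcyclohex-2-en-1-one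
Product: 16 (4S)-2-hydroxy-4-[(2R,3R)-3-hydroxy-4-(methoxymethoxy)butan-2-yl]-4,5-dimethylcyclohexa-2,5-dien-1-one
Conditions: Cu(OAc)2 (20 mol %), air, MeOH, rt
Reagents that add atoms: none
Why: Copper-catalysed aerobic oxidation of the α-ketol to the 1,2-dione, which enolises towards C8 to the cross-conjugated diosphenol; an isolated secondary alcohol is not oxidised under these conditions.

**Step 12**
Reactants: 17 (2S)-2-methylbutan-1-ol
Product: 18 (2S)-2-methylbutanal
Conditions: TEMPO (1 mol %), KBr, NaOCl, NaHCO3, CH2Cl2/H2O, 0 °C; dried solution used at once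
Reagents that add atoms: none
Why: Oxoammonium (TEMPO) oxidation at 0 °C and mildly basic pH is a standard way to α-branched aldehydes without racemisation; the volatile aldehyde is not stored.

**Step 13**
Reactants: 18 (2S)-2-methylbutanal; 19 ethyl (2E)-4-(diethoxyphosphoryl)but-2-enoate
Product: 20 ethyl (2E,4E,6S)-6-methylocta-2,4-dienoate
Conditions: LiN(SiMe3)2, THF, −78 to 0 °C
Reagents that add atoms: none
Why: Vinylogous Horner–Wadsworth–Emmons olefination; the stabilised phosphonate anion gives the (2E,4E)-dienoate and is too weak a base to epimerise the α-centre of 18 at low temperature.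

**Step 14**
Reactants: 20 ethyl (2E,4E,6S)-6-methylocta-2,4-dienoate
Product: 21 (2E,4E,6S)-6-methylocta-2,4-dienoic acid
Conditions: LiOH, THF/MeOH/H2O, rt; then 1 M HCl
Reagents that add atoms: lithium hydroxide, [Li+].[OH-]
Why: Ester saponification; hydroxide does not deprotonate the remote allylic centre.

**Step 15**
Reactants: 16 (4S)-2-hydroxy-4-[(2R,3R)-3-hydroxy-4-(methoxymethoxy)butan-2-yl]-4,5-dimethylcyclohexa-2,5-dien-1-one; 21 (2E,4E,6S)-6-methylocta-2,4-dienoic acid (3 equiv)
Product: 23 bis-dienoate methoxymethyl ether (16 acylated at O1 and O7), via mixed anhydride 22 (not isolated)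
Conditions: 2,4,6-Cl3C6H2COCl, Et3N, THF, rt; then 16, DMAP, toluene, rt to 40 °C
Reagents that add atoms: none
Why: Yamaguchi esterification: the mixed anhydride acylates both the acidic diosphenol hydroxyl and the hindered C1 alcohol under DMAP catalysis; with the same acyl group on both oxygens any acyl transfer is degenerate, and the O7 ester later keeps C8 from acting as a nucleophile.

**Step 16**
Reactants: 23 bis-dienoate methoxymethyl ether
Product: 24 bis-dienoate primary alcohol (O2–H)
Conditions: Me2BBr, CH2Cl2, −78 °C; then THF/sat. NaHCO3, 0 °C
Reagents that add atoms: none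
Why: Lewis acid cleavage of the methoxymethyl acetal (bromide attack on the activated acetal carbon) at low temperature leaves the esters and the dienone alone; buffered work-up and immediate use limit migration of the C1 acyl group to O2.

**Step 17**
Reactants: 24 bis-dienoate primary alcohol
Product: 25 bis-dienoate aldehyde (C2 aldehyde)
Conditions: Dess–Martin periodinane, NaHCO3, CH2Cl2, 0 °C to rt
Reagents that add atoms: none
Why: Dess–Martin oxidation of a primary alcohol under buffered, near-neutral conditions should give the α-acyloxy aldehyde without epimerising C1 and cannot over-oxidise.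

**Step 18**
Reactants: 25 bis-dienoate aldehyde
Product: 26 silyl trienol ether aldehyde (O6-TBS, C3 exocyclic methylene)
Conditions: t-BuMe2SiOTf (1.2 equiv), i-Pr2NEt, CH2Cl2, −78 to −40 °C; cold NaHCO3 work-up, used at once
Reagents that add atoms: tert-butyldimethylsilyl trifluoromethanesulfonate, CC(C)(C)[Si](C)(C)OS(=O)(=O)C(F)(F)F
Why: Soft enolisation: the silyl triflate silylates the dienone oxygen, which is far more basic than the α-acyloxy aldehyde or the ester carbonyls, and the amine removes a proton from the C3 methyl, the only position available, to give the cross-conjugated trienol ether; low temperature, a hindered amine and a small excess of triflate are meant to keep the aldehyde from being enol-silylated.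

**Step 19**
Reactants: 26 silyl trienol ether aldehyde
Product: 27 septeremophilane G 7-O-[(2E,4E,6S)-6-methylocta-2,4-dienoate]
Conditions: BF3·OEt2, CH2Cl2, −78 °C; sat. NaHCO3
Reagents that add atoms: none
Why: Vinylogous Mukaiyama aldol addition: BF3 binds the C2 aldehyde oxygen, the terminal methylene C3 of the silyl trienol ether attacks C2, and the O6-silyl oxocarbenium ion then loses its silyl group as the silyl fluoride to return the cross-conjugated dienone. The closest known reaction type is the Lewis acid-mediated γ-selective addition of silyl dienol ethers to aldehydes, used here intramolecularly. Ring A closes in a favoured 6-(enolendo)-exo-trig mode through a chair in which the in-plane C9–C8 bond is equatorial, the C9 methyl axial, the C10 methyl equatorial and the C1 ester axial. The face of C3 that reacts is fixed by C9, because the chain can only reach the side of the ring B plane on which C10 stands. The new stereocentre C2 is controlled by C1: with a monodentate Lewis acid the C2=O bond should lie anti to the axial C1–O bond (opposed dipoles), so the new oxygen becomes axial and trans to the ester. The step needs γ-selectivity: C3 is the unhindered terminus and its attack restores the dienone, attack through C5 would give a bridged bicyclo[3.3.1] skeleton with loss of conjugation, and C8 is not nucleophilic because O7 is an enol ester. The quaternary C9 keeps 26 from tautomerising to an arene, and the low temperature disfavours 1,2-shift of the C9 substituents.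

**Step 20**
Reactants: 27 septeremophilane G 7-O-[(2E,4E,6S)-6-methylocta-2,4-dienoate]
Product: 28 septeremophilane G
Conditions: K2CO3 (0.2 equiv), MeOH, 0 °C; pH 7 buffer
Reagents that add atoms: none
Why: Base-catalysed methanolysis: the enol ester of the diosphenol is an activated ester (its leaving group is comparable to a phenoxide) and should be cleaved far faster than the hindered secondary dienoate, while the trans-diaxial O1/O2 arrangement blocks acyl migration through a cyclic orthoester.

## Compound list

1 | 2-methylcyclohexane-1,3-dione | CC1C(=O)CCCC1=O | starting material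
2 | 3-(2-methylpropoxy)-2-methylcyclohex-2-en-1-one | CC1=C(OCC(C)C)CCCC1=O | intermediate
3 | 3-(2-methylpropoxy)-1,2-dimethylcyclohex-2-en-1-ol (racemic tertiary allylic alcohol, not isolated) | CC(C)COC1=C(C)C(C)(O)CCC1 | intermediate
4 | 2,3-dimethylcyclohex-2-en-1-one | CC1=C(C)C(=O)CCC1 | intermediate
5 | (1R)-2,3-dimethylcyclohex-2-en-1-ol | O[C@H]1C(C)=C(C)CCC1 | intermediate
6 | (1R)-2,3-dimethylcyclohex-2-en-1-yl propanoate | CCC(=O)O[C@H]1C(C)=C(C)CCC1 | intermediate
7 | {[(1E)-1-{[(1R)-2,3-dimethylcyclohex-2-en-1-yl]oxy}prop-1-en-1-yl]oxy}trimethylsilane (not isolated) | C/C=C(/O[Si](C)(C)C)O[C@H]1C(C)=C(C)CCC1 | intermediate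
8 | trimethylsilyl (2R)-2-[(1R)-1,2-dimethylcyclohex-2-en-1-yl]propanoate (not isolated) | C[Si](C)(C)OC(=O)[C@H](C)[C@@]1(C)CCCC=C1C | intermediate
9 | (2R)-2-[(1R)-1,2-dimethylcyclohex-2-en-1-yl]propanoic acid | OC(=O)[C@H](C)[C@@]1(C)CCCC=C1C | intermediate
10 | (2R)-2-[(1R)-1,2-dimethylcyclohex-2-en-1-yl]propanoyl chloride (not isolated) | ClC(=O)[C@H](C)[C@@]1(C)CCCC=C1C | intermediate
11 | (2R)-N-methoxy-N-methyl-2-[(1R)-1,2-dimethylcyclohex-2-en-1-yl]propanamide | CON(C)C(=O)[C@H](C)[C@@]1(C)CCCC=C1C | intermediate
12 | (3R)-3-[(1R)-1,2-dimethylcyclohex-2-en-1-yl]-1-(methoxymethoxy)butan-2-one | COCOCC(=O)[C@H](C)[C@@]1(C)CCCC=C1C | intermediate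
13 | (2R,3R)-3-[(1R)-1,2-dimethylcyclohex-2-en-1-yl]-1-(methoxymethoxy)butan-2-ol | COCOC[C@H](O)[C@H](C)[C@@]1(C)CCCC=C1C | intermediate
14 | (4R)-4-[(2R,3R)-3-hydroxy-4-(methoxymethoxy)butan-2-yl]-3,4-dimethylcyclohex-2-en-1-one | COCOC[C@H](O)[C@H](C)[C@@]1(C)CCC(=O)C=C1C | intermediate
15 | (4R)-6-hydroxy-4-[(2R,3R)-3-hydroxy-4-(methoxymethoxy)butan-2-yl]-3,4-dimethylcyclohex-2-en-1-one (both epimers at the ring carbinol carbon, which is C7 in the numbering of the target) | COCOC[C@H](O)[C@H](C)[C@@]1(C)CC(O)C(=O)C=C1C | intermediate
16 | (4S)-2-hydroxy-4-[(2R,3R)-3-hydroxy-4-(methoxymethoxy)butan-2-yl]-4,5-dimethylcyclohexa-2,5-dien-1-one | COCOC[C@H](O)[C@H](C)[C@@]1(C)C=C(O)C(=O)C=C1C | intermediate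
17 | (2S)-2-methylbutan-1-ol | CC[C@H](C)CO | starting material
18 | (2S)-2-methylbutanal | CC[C@H](C)C=O | intermediate
19 | ethyl (2E)-4-(diethoxyphosphoryl)but-2-enoate | CCOC(=O)/C=C/CP(=O)(OCC)OCC | starting material
20 | ethyl (2E,4E,6S)-6-methylocta-2,4-dienoate | CC[C@H](C)/C=C/C=C/C(=O)OCC | intermediate
21 | (2E,4E,6S)-6-methylocta-2,4-dienoic acid | CC[C@H](C)/C=C/C=C/C(=O)O | intermediate
22 | (2E,4E,6S)-6-methylocta-2,4-dienoic 2,4,6-trichlorobenzoic anhydride (not isolated) | CC[C@H](C)/C=C/C=C/C(=O)OC(=O)c1c(Cl)cc(Cl)cc1Cl | intermediate
23 | (2R,3R)-1-(methoxymethoxy)-3-[(1S)-1,2-dimethyl-5-{[(2E,4E,6S)-6-methylocta-2,4-dienoyl]oxy}-4-oxocyclohexa-2,5-dien-1-yl]butan-2-yl (2E,4E,6S)-6-methylocta-2,4-dienoate | COCOC[C@H](OC(=O)/C=C/C=C/[C@@H](C)CC)[C@H](C)[C@@]1(C)C=C(OC(=O)/C=C/C=C/[C@@H](C)CC)C(=O)C=C1C | intermediate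
24 | (2R,3R)-1-hydroxy-3-[(1S)-1,2-dimethyl-5-{[(2E,4E,6S)-6-methylocta-2,4-dienoyl]oxy}-4-oxocyclohexa-2,5-dien-1-yl]butan-2-yl (2E,4E,6S)-6-methylocta-2,4-dienoate | OC[C@H](OC(=O)/C=C/C=C/[C@@H](C)CC)[C@H](C)[C@@]1(C)C=C(OC(=O)/C=C/C=C/[C@@H](C)CC)C(=O)C=C1C | intermediate
25 | (2R,3R)-1-oxo-3-[(1S)-1,2-dimethyl-5-{[(2E,4E,6S)-6-methylocta-2,4-dienoyl]oxy}-4-oxocyclohexa-2,5-dien-1-yl]butan-2-yl (2E,4E,6S)-6-methylocta-2,4-dienoate | O=C[C@H](OC(=O)/C=C/C=C/[C@@H](C)CC)[C@H](C)[C@@]1(C)C=C(OC(=O)/C=C/C=C/[C@@H](C)CC)C(=O)C=C1C | intermediate
26 | (2R,3R)-3-[(1S)-4-{[tert-butyl(dimethyl)silyl]oxy}-1-methyl-6-methylidene-3-{[(2E,4E,6S)-6-methylocta-2,4-dienoyl]oxy}cyclohexa-2,4-dien-1-yl]-1-oxobutan-2-yl (2E,4E,6S)-6-methylocta-2,4-dienoate | C=C1C=C(O[Si](C)(C)C(C)(C)C)C(OC(=O)/C=C/C=C/[C@@H](C)CC)=C[C@]1(C)[C@@H](C)[C@@H](OC(=O)/C=C/C=C/[C@@H](C)CC)C=O | intermediate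
27 | septeremophilane G 7-O-[(2E,4E,6S)-6-methylocta-2,4-dienoate] (enol ester at O7, free axial C2 hydroxyl) | CC[C@H](C)/C=C/C=C/C(=O)O[C@H]1[C@H](O)CC2=CC(=O)C(OC(=O)/C=C/C=C/[C@@H](C)CC)=C[C@]2(C)[C@H]1C | intermediate
28 | septeremophilane G | CC[C@H](C)/C=C/C=C/C(=O)O[C@H]1[C@H](O)CC2=CC(=O)C(O)=C[C@]2(C)[C@H]1C | target

## Step count and least certain steps

Total step count: 20. Longest linear sequence: 17 steps (steps 1–11 and 15–20); steps 12–14 make acid 21 in a side branch.

**Step 19 (key step).** The most likely failure is erosion of facial selectivity at the aldehyde. The two chair transition states differ only in the orientation of C2=O relative to the axial C1–O bond, and any two-point binding of the Lewis acid to O1 (or the ester carbonyl) and the aldehyde would favour the cis-hydroxy ester. Protodesilylation of 26 back to 25 is the second concern. Fallback, setting out from 26: if the closure gives mainly the C2 epimer of 27, the cis-hydroxy ester F1 with an equatorial hydroxyl, then F1 is submitted to a Mitsunobu reaction (PPh3, diisopropyl azodicarboxylate, 4-nitrobenzoic acid). This inverts C2 and gives the axial 4-nitrobenzoate F2 of the required trans series. No acyloxonium participation is expected in F1 because its leaving group is not antiperiplanar to the axial C1 ester. Methanolysis of F2 under the conditions of step 20 then removes the nitrobenzoate together with the O7 ester, and the route is rejoined at 28.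

**Step 18.** The likely failure is competing enol silylation of the α-acyloxy aldehyde, with loss of the C1 configuration, or premature triflate-promoted ring closure. Fallback, setting out from 24: the order of aldehyde formation and silylation is reversed. The primary alcohol is protected with allyl chloroformate and pyridine as the allyl carbonate F3 at O2. The dienone of F3 is converted with t-BuMe2SiOTf and Et3N into the silyl trienol ether allyl carbonate F4 while no aldehyde is present. The carbonate of F4 is removed under neutral conditions with Pd(PPh3)4 (zerovalent palladium) and dimedone to give the silyl trienol ether primary alcohol F5 with the silyl group intact. Dess–Martin oxidation of F5 buffered with pyridine then gives 26, where the route is rejoined.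

**Step 5.** The likely failure is leakage at C10, through incomplete (E)-selectivity in the enolisation or through competition from the boat-like transition state. In cyclohexenyl esters the chair places the silyloxy group over the ring, so the margin may be modest. Fallback, setting out from 5: an Eschenmoser–Claisen rearrangement with 1,1-dimethoxy-N,N-dimethylpropan-1-amine in xylenes at 140 °C gives the dimethylamide F6 corresponding to acid 9, that is (2R)-N,N-dimethyl-2-[(1R)-1,2-dimethylcyclohex-2-en-1-yl]propanamide. This proceeds through a ketene N,O-acetal of a single geometry, with the methyl cis to the allylic oxygen, so the C10 ratio then rests on the chair–boat preference alone. Addition of (methoxymethoxy)methyllithium to F6 gives ketone 12 directly, where the route is rejoined. This bypass is held in reserve because the thermal exchange on the hindered alcohol and the organolithium addition to a hindered dimethylamide are less certain than steps 4–7.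

**Step 9.** The likely failure is partial oxidation of the free C1 carbinol to the ketone, or slow conversion of the hindered alkene. Fallback, setting out from 13: the alcohol is silylated (Et3SiCl, imidazole) to the triethylsilyl ether F7 of the cyclohexene. Allylic oxidation of F7 with the stoichiometric CrO3·3,5-dimethylpyrazole complex at −20 °C gives the silylated enone F8 with the carbinol still masked. Mild acid (pyridinium p-toluenesulfonate, MeOH) then converts F8 into 14, where the route is rejoined.

**Step 10.** The likely failure is addition of the enolate to the sulfonimine by-product, or reversible conjugate addition of the C1 alkoxide to C4 before enolisation is complete. Fallback, setting out from 14: a base-free α′-acetoxylation with Mn(OAc)3 in refluxing benzene gives the α′-acetoxy enone F9 as a mixture of epimers. Methanolysis of F9 with K2CO3 in MeOH returns 15, where the route is rejoined.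

## Further compounds

F1 | step 19 | cis-hydroxy ester, the C2 epimer of 27 (2-epi-septeremophilane G 7-O-dienoate) | CC[C@H](C)/C=C/C=C/C(=O)O[C@H]1[C@@H](O)CC2=CC(=O)C(OC(=O)/C=C/C=C/[C@@H](C)CC)=C[C@]2(C)[C@H]1C
F2 | step 19 | axial 4-nitrobenzoate, the 2-O-(4-nitrobenzoyl) derivative of 27 | CC[C@H](C)/C=C/C=C/C(=O)O[C@H]1[C@H](OC(=O)c3ccc(cc3)[N+](=O)[O-])CC2=CC(=O)C(OC(=O)/C=C/C=C/[C@@H](C)CC)=C[C@]2(C)[C@H]1C
F3 | step 18 | allyl carbonate of 24 (at O2) | C=CCOC(=O)OC[C@H](OC(=O)/C=C/C=C/[C@@H](C)CC)[C@H](C)[C@@]1(C)C=C(OC(=O)/C=C/C=C/[C@@H](C)CC)C(=O)C=C1C
F4 | step 18 | silyl trienol ether allyl carbonate (O6-TBS, O2-allyloxycarbonyl) | C=C1C=C(O[Si](C)(C)C(C)(C)C)C(OC(=O)/C=C/C=C/[C@@H](C)CC)=C[C@]1(C)[C@@H](C)[C@@H](OC(=O)/C=C/C=C/[C@@H](C)CC)COC(=O)OCC=C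
F5 | step 18 | silyl trienol ether primary alcohol (O6-TBS, O2–H) | C=C1C=C(O[Si](C)(C)C(C)(C)C)C(OC(=O)/C=C/C=C/[C@@H](C)CC)=C[C@]1(C)[C@@H](C)[C@@H](OC(=O)/C=C/C=C/[C@@H](C)CC)CO
F6 | step 5 | (2R)-N,N-dimethyl-2-[(1R)-1,2-dimethylcyclohex-2-en-1-yl]propanamide | CN(C)C(=O)[C@H](C)[C@@]1(C)CCCC=C1C
F7 | step 9 | triethylsilyl ether of 13 | COCOC[C@H](O[Si](CC)(CC)CC)[C@H](C)[C@@]1(C)CCCC=C1C
F8 | step 9 | silylated enone, the triethylsilyl ether of 14 | COCOC[C@H](O[Si](CC)(CC)CC)[C@H](C)[C@@]1(C)CCC(=O)C=C1C
F9 | step 10 | α′-acetoxy enone (acetate of 15 at the ring carbinol) | COCOC[C@H](O)[C@H](C)[C@@]1(C)CC(OC(C)=O)C(=O)C=C1C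
A1 | alternative 1 | bicyclic enone with C1 ketone, C9=C10 alkene and C6 dioxolane ketal | O=C1CC[C@@H]2CC3(OCCO3)CCC2=C1
A2 | alternative 1 | chloromethyl trimethylsilylmethyl sulfide | C[Si](C)(C)CSCCl
A3 | alternative 1 | cis-fused thiolane tricycle across C9–C10 with C1 ketone and C6 ketal | O=C1CC[C@@H]2CC3(OCCO3)CC[C@@]24CSC[C@H]41
A4 | alternative 2 | 6-(but-3-en-2-yl)-6-methyl-7-methylidenedeca-1,9-dien-4-one (acyclic tetraene) | C=C[C@H](C)[C@@](C)(CC(=O)CC=C)C(=C)CC=C
A5 | alternative 2 | bicyclic diene ketone with C1=C2 and C4=C5 alkenes, C7 ketone and cis C9/C10 methyls | C1=CCC2=CCC(=O)C[C@]2(C)[C@H]1C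
A6 | alternative 3 | (6R,7E)-6,7-dimethyldeca-7,9-dien-1-yn-5-one (acyclic dienynone) | C#CCCC(=O)[C@H](C)/C(C)=C/C=C
A7 | alternative 3 | cis-1,8a-dimethyl-3,4,6,8a-tetrahydronaphthalen-2(1H)-one | O=C1CCC2=CCC=C[C@]2(C)[C@H]1C
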